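The constants of the crystal step and of the isomer step bear most on which change to this charge is worth a next run.

    solid substrate ⇌ dissolved substrate, rate k1*(cs1 - [dissolved substrate]) while solid is left; crystals form when [dissolved substrate] > cs1 (cs1 = 0.13 M, k1 = 0.0118 min⁻¹)
    dissolved substrate + partner → target (k2 = 1.80 M⁻¹ min⁻¹)
    2 dissolved substrate → side product (k3 = 2.49 M⁻¹ min⁻¹)
    solid product ⇌ target, rate k4*(cs4 - [target]) while solid is left; crystals form when [target] > cs4 (cs4 = 0.068 M, k4 = 0.789 min⁻¹)
    partner + protic impurity → quenched reagent (k5 = 0.192 M⁻¹ min⁻¹)
    2 partner → homo dimer (k6 = 0.0198 M⁻¹ min⁻¹)
    target ⇌ isomer of the product (K7 = 0.56, k7 = 0.00404 min⁻¹)

solid substrate 0.20 M; partner 0.600 M; protic impurity 0.0400 M; time 8.0 h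

- maple: doubling the solubility in step 4, all else as stated
- alder: doubling the amount of partner, all else as stated
- cedar: doubling the dissolution coefficient of step 4, all else as stated
- birch: doubling the solubility in step 1, all else as stated

- a species is counted by the solid substrate in it: one side product counts as two
- amounts and yields of target count solid product too
- two of one species on the left: rate k times its square, two consumed each time
- given per volume of solution although it is solid: solid substrate, solid product
- at the start none of the solid substrate is in solution
- run time (flask): 8.0 h

* target and solid product together at 8.0 h, in percent of the solid substrate charged
* the change that raises the amount of target and solid product together at 8.0 h, in percent of the solid substrate charged most ("none" if none brings more than 2 percentage points) (maple / alder / cedar / birch / none)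
* amount of target and solid product together at 8.0 h, in percent of the solid substrate charged, after cedar

**Fast exchange.** Crystals and dissolved target exchange on a time of 1.27 min, the reciprocal of their dissolution coefficient, which is far shorter than the 1.03 h relaxation half-life of target and isomer. So the crystal step is taken as balanced, and while solid product stands, dissolved target is held at its solubility S, 0.068 M. The isomer step, with a half-life short against the run, then carries the isomer towards K·S, with K its equilibrium constant: thermodynamic control.

**Isomer ceiling.** Dividing by the charge A of solid substrate gives I = K·S/A = 19.0%. This isomer ceiling is the share of the charge that the isomer approaches from below while crystals stand. Late in the run, target and solid product together then come down from above towards 81.0%, less whatever side product takes.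

**Next run.** The dissolution coefficient does not appear in I, so cedar is expected to leave the yield as it is. Maple doubles S and lifts the ceiling to 38.0%, so maple is struck out. Alder and birch leave I unchanged, so this reckoning looks for any gain from them in the side product, and it does not rank the two.

**The result.** The forecast gives 72.7%, alder and 72.7% after cedar, holding that “Target saturates at 0.068 M, so crystals hold it there.” The simulation gives 71.9%, and 71.9% after cedar. Maple changes the yield by −14 percentage points, and alder gains most, 4.3 points. At 8.00 h the flask holds 18.3% as isomer, under I, and 9.76% as side product. The neighbour charged with 1.5 M of partner keeps the same I and still holds 42.8% as solid product. Its side product of 4.85% then leaves 76.2% by the reckoning, and that neighbour gives 76.8%, with 18.3% as isomer.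

The constants used here are invented; the flask was simulated.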